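Does this flask come to rest within its time, and how does the substrate divide between ring and open dimer?

    2 substrate → open dimer (k1 = 0.184 M⁻¹ s⁻¹)
    substrate → ring (k2 = 0.00502 s⁻¹)

substrate 0.052 M; time 8.0 h

- a species is counted by the substrate in it: one open dimer counts as two
- a step written with two of one species runs at k times the square of its concentration and takes two of it each time
- the reaction counts as stopped when no species that holds the substrate changes by six tenths of a point or more over the second half of the time
- run time (flask): 8.0 h

1. which holds at 8.0 h: what has brought the reaction to rest, or that it has not come to rest (it is still moving / all of the substrate has reacted / forward and back rates have come level)
2. how much of the substrate has reacted by 8.0 h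
3. how much ring there is at 8.0 h, in percent of the substrate charged
4. how much open dimer there is at 8.0 h, in percent of the substrate charged

Turned round, for this flask to be still moving at the end, its substrate life has to stand comparable with its time. In this flask, ring closure by step 2 alone halves the substrate in 2.3 min, far shorter than 8.0 h, and the dimer step adds to that loss. Neither step runs back and that half-life is shorter than the time, so I expect the substrate to react to the end, which leaves the split. For the opposite split, the ring share has to stand above 0.5.

The substrate's balance has two losses: 2 × dimer constant × substrate squared, and ring constant × substrate. Ring receives the second, so its part of each loss grows as the substrate falls. I write:

channel ratio = 2 × dimer constant × substrate charged / ring constant = 3.81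

This channel ratio, a selectivity factor, compares the substrate's two losses at the start. Summing the balance from the charge down to nothing gives:

ring share = ln(1 + channel ratio) / channel ratio = 41.2%

So this flask stands below the opposite split, with 58.8% as open dimer.

The forecast says that all of the substrate has reacted, with conversion 100%, ring 41.2% and open dimer 58.8%, reasoning that “both steps are irreversible, so the product split is then fixed”.

In the flask, all of the substrate has reacted, with conversion 100%, ring 41.2% and open dimer 58.8%. Its charge lies above 0.0343 M, the amount at which ring and open dimer hold the same. At that amount the channel ratio is 2.51, and the ring share is 50.0%.

For the neighbour flask with 0.021 M of substrate, the channel ratio is 1.54, which gives a ring share of 60.5%. That flask ends with ring 60.5% and open dimer 39.5%.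

Its constants are assumed; no experiment stands behind them.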